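**Retrosynthetic overview**

1. Feature: in the side chain on ring B, C-α (benzylic carbinol on the para-oxygenated ring C), C-β (bearing ring B) and C-γ (CH2OH) form a 1,3-diol. It is treated as an opened trans-4,5-diaryl-1,3-dioxane (O3–C4 = O–C-α, C5 = C-β, C6 = C-γ).
2. Key disconnection: the C-β–C-γ bond, the C-α–O bond and the acetal lead back to (E)-stilbene 6 (ring C with ring B as its bromo pivalate) and two formaldehyde units (enantioselective Prins reaction). The stilbene comes from a Horner–Wadsworth–Emmons reaction.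
3. Lactone: the ring-B–CH2 bond comes from copper-catalysed opening of cyclopropane lactone 14 ((R)-epichlorohydrin plus dimethyl malonate) by the aryl Grignard reagent from 10. The ring-A benzyl enters by enolate alkylation, and dealkoxycarbonylation gives the trans lactone.
4. Ring order: dioxane (step 5); bicyclic cyclopropane lactone (step 7, side branch); cyclopropane opened to leave the butyrolactone (step 8); dioxane opened (step 11); benzyl ethers removed (step 12).

Key step: step 5

Remark 1: the facial preference of the confined acid cannot be predicted for a 1,2-diaryl alkene; the catalyst enantiomer that gives the (4R,5R)-dioxane is assumed to be found in a first screening run.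
Remark 2: (R)-epichlorohydrin is assumed to react with malonate by epoxide opening and re-closure, which leads to the (1S,5R)-lactone 14.
Remark 3: alcohol 1 is taken as a catalogue compound.

**Route**

Step 1
Reactants: 1 4-(benzyloxy)-3-methoxybenzyl alcohol
Product: 2 4-(benzyloxy)-3-methoxybenzyl bromide
Conditions: PBr3 (0.4 equiv), Et2O, 0 °C; used without storage
Reagents that add atoms: phosphorus tribromide, BrP(Br)Br
Why: Bromination of an electron-rich benzylic alcohol through its phosphite ester (SN2 displacement by bromide), with no stereocentre involved.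

Step 2
Reactants: 2 4-(benzyloxy)-3-methoxybenzyl bromide
Product: 3 diethyl [4-(benzyloxy)-3-methoxybenzyl]phosphonate
Conditions: P(OEt)3 (neat), 130 °C
Reagents that add atoms: triethyl phosphite, CCOP(OCC)OCC
Why: Michaelis–Arbuzov reaction of a reactive benzylic bromide, driven by loss of volatile ethyl bromide.

Step 3
Reactants: 3 diethyl [4-(benzyloxy)-3-methoxybenzyl]phosphonate; 4 5-bromo-2-hydroxy-3-methoxybenzaldehyde
Product: 5 (E)-2-[2-(4-benzyloxy-3-methoxyphenyl)ethenyl]-4-bromo-6-methoxyphenol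
Conditions: KOtBu (2.3 equiv), DMF/THF, 0 °C → rt; aq. NH4Cl
Reagents that add atoms: none
Why: Horner–Wadsworth–Emmons olefination in which the first equivalent of base converts 4 into its phenoxide (so no ortho acyl group is present that could migrate to the β-oxido phosphonate) and the benzylphosphonate carbanion gives the (E)-alkene by reversible addition and syn-elimination of diethyl phosphate.

Step 4
Reactants: 5 (E)-2-[2-(4-benzyloxy-3-methoxyphenyl)ethenyl]-4-bromo-6-methoxyphenol
Product: 6 (E)-2-[2-(4-benzyloxy-3-methoxyphenyl)ethenyl]-4-bromo-6-methoxyphenyl pivalate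
Conditions: PivCl, Et3N, DMAP (cat.), CH2Cl2, 0 °C → rt
Reagents that add atoms: pivaloyl chloride, CC(C)(C)C(=O)Cl
Why: DMAP-catalysed O-acylation of the phenol, giving an acid-stable ester that lowers the donor strength of ring B for the next step.

Step 5
Reactants: 6 (E)-2-[2-(4-benzyloxy-3-methoxyphenyl)ethenyl]-4-bromo-6-methoxyphenyl pivalate; 7 formaldehyde (two equivalents, supplied as paraformaldehyde)
Product: 8 2-[(4R,5R)-4-(4-benzyloxy-3-methoxyphenyl)-1,3-dioxan-5-yl]-4-bromo-6-methoxyphenyl pivalate (trans-dioxane)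
Conditions: (CH2O)n (5 equiv), confined chiral imidodiphosphate-type Brønsted acid (iIDP or IDPi, 5 mol%), CHCl3/cyclohexane, 25 °C
Reagents that add atoms: none
Why: Proposed new method: the confined acid protonates a formaldehyde oligomer (hemiformal) and delivers its oxocarbenium carbon to the alkene carbon next to ring B, so that positive charge grows on the carbon next to the para-benzyloxyphenyl ring C, and the far hemiformal oxygen closes onto that carbon in one strongly asynchronous event or through a contact ion pair held in the catalyst pocket. The closest known reactions are the catalytic asymmetric intermolecular Prins reaction of terminal styrenes with paraformaldehyde under confined imidodiphosphate-type acids, which gives 4-aryl-1,3-dioxanes, and the acid-mediated Prins reaction of β-substituted para-alkoxystyrenes, which gives trans-4-aryl-5-substituted dioxanes; a 1,2-diaryl alkene has not been used in either. The only ring formed, the 1,3-dioxane, is assembled from three components: the C5–C6 bond forms first and the ring closes by O3–C4 bond formation, a six-membered capture of the benzylic cation by oxygen (overall a formal [4+2] addition of a CH2=O+–CH2–O unit across the alkene). C5 is set in the C–C bond-forming event by the chiral anion, which selects the alkene face (catalyst enantiomer chosen to give 5R), and C4 follows as 4R because both new bonds add to the same face of the (E)-alkene and because the trans-diequatorial dioxane is also the more stable isomer if the benzylic C–O bond opens and re-closes. The step needs regio-, diastereo-, enantio- and chemoselectivity: the para-alkoxy donor of ring C, set against a ring B whose ortho oxygen is acylated and which carries bromine, fixes where the cation develops, and the same deactivation keeps ring B out of Friedel–Crafts hydroxymethylation.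

Step 6
Reactants: 8 2-[(4R,5R)-4-(4-benzyloxy-3-methoxyphenyl)-1,3-dioxan-5-yl]-4-bromo-6-methoxyphenyl pivalate
Product: 10 (4R,5R)-5-(2-benzyloxy-5-bromo-3-methoxyphenyl)-4-(4-benzyloxy-3-methoxyphenyl)-1,3-dioxane, via sodium phenoxide 9 (not isolated)
Conditions: NaOMe (1.5 equiv), MeOH/THF, 40 °C; evaporate; BnBr, DMF, 50 °C
Reagents that add atoms: benzyl bromide, BrCc1ccccc1
Why: Transesterification of the aryl pivalate by methoxide followed by Williamson etherification of the phenoxide replaces the ester by an ether that tolerates a Grignard reagent, and neither stereocentre is touched.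

Step 7
Reactants: 11 (R)-epichlorohydrin; 12 dimethyl malonate
Product: 14 methyl (1S,5R)-2-oxo-3-oxabicyclo[3.1.0]hexane-1-carboxylate, via epoxymalonate 13 (not isolated)
Conditions: NaOMe, MeOH, 0 °C → reflux
Reagents that add atoms: none
Why: Tandem alkylation–cyclopropanation–lactonisation in which malonate opens the epoxide at CH2, the alkoxide re-closes to epoxide 13 by displacing chloride, the malonate carbanion opens 13 in a 3-exo-tet SN2 step with inversion and the cis CH2O– lactonises, so C5 comes from the chiral pool and C1 is fixed by the cis ring fusion.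

Step 8
Reactants: 10 (4R,5R)-5-(2-benzyloxy-5-bromo-3-methoxyphenyl)-4-(4-benzyloxy-3-methoxyphenyl)-1,3-dioxane; 14 methyl (1S,5R)-2-oxo-3-oxabicyclo[3.1.0]hexane-1-carboxylate
Product: 16 methyl (3S,4R)-4-{4-benzyloxy-3-[(4R,5R)-4-(4-benzyloxy-3-methoxyphenyl)-1,3-dioxan-5-yl]-5-methoxybenzyl}-2-oxotetrahydrofuran-3-carboxylate, via arylmagnesium bromide 15 (not isolated)
Conditions: Mg, LiCl, THF, 25 °C; then CuI (20 mol%), 14 (1.2 equiv), THF, −30 → 0 °C; aq. NH4Cl
Reagents that add atoms: none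
Why: Copper-catalysed homoconjugate (SN2-type) addition of the aryl Grignard reagent to the doubly activated cyclopropane at its unsubstituted CH2 cleaves the C1–C6 bond to a stabilised enolate; the former C5 is not involved and becomes the (4R) centre, while C3 is epimerisable (drawn trans) and is reset in steps 9 and 10.

Step 9
Reactants: 16 methyl (3S,4R)-4-{4-benzyloxy-3-[(4R,5R)-4-(4-benzyloxy-3-methoxyphenyl)-1,3-dioxan-5-yl]-5-methoxybenzyl}-2-oxotetrahydrofuran-3-carboxylate; 2 4-(benzyloxy)-3-methoxybenzyl bromide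
Product: 17 methyl (3R,4R)-3-(4-benzyloxy-3-methoxybenzyl)-4-{4-benzyloxy-3-[(4R,5R)-4-(4-benzyloxy-3-methoxyphenyl)-1,3-dioxan-5-yl]-5-methoxybenzyl}-2-oxotetrahydrofuran-3-carboxylate
Conditions: NaH, THF/DMF, 0 °C; then 2, rt
Reagents that add atoms: none
Why: C-alkylation of the sodium enolate of the malonate-type lactone ester by the benzylic bromide, which enters anti to the C4 arylmethyl group and so gives the (3R) quaternary centre.

Step 10
Reactants: 17 methyl (3R,4R)-3-(4-benzyloxy-3-methoxybenzyl)-4-{4-benzyloxy-3-[(4R,5R)-4-(4-benzyloxy-3-methoxyphenyl)-1,3-dioxan-5-yl]-5-methoxybenzyl}-2-oxotetrahydrofuran-3-carboxylate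
Product: 18 (3R,4R)-3-(4-benzyloxy-3-methoxybenzyl)-4-{4-benzyloxy-3-[(4R,5R)-4-(4-benzyloxy-3-methoxyphenyl)-1,3-dioxan-5-yl]-5-methoxybenzyl}dihydrofuran-2(3H)-one
Conditions: LiCl, H2O, DMSO, 140 °C; then DBU (0.2 equiv), toluene, 80 °C
Reagents that add atoms: none
Why: Krapcho dealkoxycarbonylation (chloride SN2 at the methyl ester, loss of CO2, protonation of the lactone enolate) re-forms C3, and base equilibration should deliver the thermodynamically favoured 3,4-trans (3R) lactone while C4 is untouched.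

Step 11
Reactants: 18 (3R,4R)-3-(4-benzyloxy-3-methoxybenzyl)-4-{4-benzyloxy-3-[(4R,5R)-4-(4-benzyloxy-3-methoxyphenyl)-1,3-dioxan-5-yl]-5-methoxybenzyl}dihydrofuran-2(3H)-one
Product: 20 (3R,4R)-3-(4-benzyloxy-3-methoxybenzyl)-4-{4-benzyloxy-3-[(1R,2R)-1-(4-benzyloxy-3-methoxyphenyl)-1,3-dihydroxypropan-2-yl]-5-methoxybenzyl}dihydrofuran-2(3H)-one, via silyl ether pyridinium triflate 19 (not isolated)
Conditions: TMSOTf (2 equiv), 2,2'-bipyridyl (3 equiv), CH2Cl2, 0 °C → rt; then H2O
Reagents that add atoms: none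
Why: Methylene acetal cleavage by a silyl triflate–pyridine base pair, in which TMSOTf activates an acetal oxygen, bipyridyl captures the O–CH2 carbon as pyridinium salt 19 and water hydrolyses it together with the silyl ether; this weakly basic sequence breaks no bond at either carbinol stereocentre and should spare the benzyl ethers and the lactone.

Step 12
Reactants: 20 (3R,4R)-3-(4-benzyloxy-3-methoxybenzyl)-4-{4-benzyloxy-3-[(1R,2R)-1-(4-benzyloxy-3-methoxyphenyl)-1,3-dihydroxypropan-2-yl]-5-methoxybenzyl}dihydrofuran-2(3H)-one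
Product: 21 (3R,4R)-3-(4-hydroxy-3-methoxybenzyl)-4-{4-hydroxy-3-[(1R,2R)-1-(4-hydroxy-3-methoxyphenyl)-1,3-dihydroxypropan-2-yl]-5-methoxybenzyl}dihydrofuran-2(3H)-one (CNP0109231.2)
Conditions: H2 (1 atm), 10% Pd/C, EtOAc/EtOH, rt
Reagents that add atoms: none
Why: Catalytic hydrogenolysis of the three aryl benzyl ethers under neutral conditions, stopped at full conversion so that the secondary benzylic alcohol is kept; no stereocentre is affected.

**Compound list**

1 | 4-(benzyloxy)-3-methoxybenzyl alcohol | OCc1ccc(OCc2ccccc2)c(OC)c1 | starting material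
2 | 4-(benzyloxy)-3-methoxybenzyl bromide | BrCc1ccc(OCc2ccccc2)c(OC)c1 | intermediate
3 | diethyl [4-(benzyloxy)-3-methoxybenzyl]phosphonate | CCOP(=O)(Cc1ccc(OCc2ccccc2)c(OC)c1)OCC | intermediate
4 | 5-bromo-2-hydroxy-3-methoxybenzaldehyde (5-bromo-o-vanillin) | COc1cc(Br)cc(C=O)c1O | starting material
5 | (E)-2-[2-(4-benzyloxy-3-methoxyphenyl)ethenyl]-4-bromo-6-methoxyphenol | COc1cc(Br)cc(/C=C/c2ccc(OCc3ccccc3)c(OC)c2)c1O | intermediate
6 | (E)-2-[2-(4-benzyloxy-3-methoxyphenyl)ethenyl]-4-bromo-6-methoxyphenyl pivalate | COc1cc(Br)cc(/C=C/c2ccc(OCc3ccccc3)c(OC)c2)c1OC(=O)C(C)(C)C | intermediate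
7 | formaldehyde (used as paraformaldehyde) | C=O | starting material
8 | 2-[(4R,5R)-4-(4-benzyloxy-3-methoxyphenyl)-1,3-dioxan-5-yl]-4-bromo-6-methoxyphenyl pivalate | COc1cc(Br)cc([C@@H]2COCO[C@H]2c2ccc(OCc3ccccc3)c(OC)c2)c1OC(=O)C(C)(C)C | intermediate
9 | 2-[(4R,5R)-4-(4-benzyloxy-3-methoxyphenyl)-1,3-dioxan-5-yl]-4-bromo-6-methoxyphenol (present as its sodium salt) | COc1cc(Br)cc([C@@H]2COCO[C@H]2c2ccc(OCc3ccccc3)c(OC)c2)c1O | intermediate (not isolated)
10 | (4R,5R)-5-(2-benzyloxy-5-bromo-3-methoxyphenyl)-4-(4-benzyloxy-3-methoxyphenyl)-1,3-dioxane | COc1cc(Br)cc([C@@H]2COCO[C@H]2c2ccc(OCc3ccccc3)c(OC)c2)c1OCc1ccccc1 | intermediate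
11 | (R)-epichlorohydrin | ClC[C@H]1CO1 | starting material
12 | dimethyl malonate | COC(=O)CC(=O)OC | starting material
13 | dimethyl 2-{[(2R)-oxiran-2-yl]methyl}malonate | COC(=O)C(C[C@@H]1CO1)C(=O)OC | intermediate (not isolated)
14 | methyl (1S,5R)-2-oxo-3-oxabicyclo[3.1.0]hexane-1-carboxylate | O=C1OC[C@@H]2C[C@]12C(=O)OC | intermediate
15 | {4-benzyloxy-3-[(4R,5R)-4-(4-benzyloxy-3-methoxyphenyl)-1,3-dioxan-5-yl]-5-methoxyphenyl}magnesium bromide | COc1cc([Mg]Br)cc([C@@H]2COCO[C@H]2c2ccc(OCc3ccccc3)c(OC)c2)c1OCc1ccccc1 | intermediate (not isolated)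
16 | methyl (3S,4R)-4-{4-benzyloxy-3-[(4R,5R)-4-(4-benzyloxy-3-methoxyphenyl)-1,3-dioxan-5-yl]-5-methoxybenzyl}-2-oxotetrahydrofuran-3-carboxylate (C3 epimerisable, drawn trans) | COC(=O)[C@H]1C(=O)OC[C@@H]1Cc1cc(OC)c(OCc2ccccc2)c([C@@H]2COCO[C@H]2c2ccc(OCc3ccccc3)c(OC)c2)c1 | intermediate
17 | methyl (3R,4R)-3-(4-benzyloxy-3-methoxybenzyl)-4-{4-benzyloxy-3-[(4R,5R)-4-(4-benzyloxy-3-methoxyphenyl)-1,3-dioxan-5-yl]-5-methoxybenzyl}-2-oxotetrahydrofuran-3-carboxylate | COc1cc(C[C@@]2(C(=O)OC)C(=O)OC[C@@H]2Cc2cc(OC)c(OCc3ccccc3)c([C@@H]3COCO[C@H]3c3ccc(OCc4ccccc4)c(OC)c3)c2)ccc1OCc1ccccc1 | intermediate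
18 | (3R,4R)-3-(4-benzyloxy-3-methoxybenzyl)-4-{4-benzyloxy-3-[(4R,5R)-4-(4-benzyloxy-3-methoxyphenyl)-1,3-dioxan-5-yl]-5-methoxybenzyl}dihydrofuran-2(3H)-one | COc1cc(C[C@H]2C(=O)OC[C@@H]2Cc2cc(OC)c(OCc3ccccc3)c([C@@H]3COCO[C@H]3c3ccc(OCc4ccccc4)c(OC)c3)c2)ccc1OCc1ccccc1 | intermediate
19 | 2,2'-bipyridinium-1-ylmethyl ether (on the benzylic oxygen) and trimethylsilyl ether (on the primary oxygen) of diol 20, triflate salt; drawn with silicon on the primary oxygen, the regioisomer would give the same diol | COc1cc(C[C@H]2C(=O)OC[C@@H]2Cc2cc(OC)c(OCc3ccccc3)c([C@H](CO[Si](C)(C)C)[C@@H](OC[n+]3ccccc3-c3ccccn3)c3ccc(OCc4ccccc4)c(OC)c3)c2)ccc1OCc1ccccc1.[O-]S(=O)(=O)C(F)(F)F | intermediate (not isolated)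
20 | (3R,4R)-3-(4-benzyloxy-3-methoxybenzyl)-4-{4-benzyloxy-3-[(1R,2R)-1-(4-benzyloxy-3-methoxyphenyl)-1,3-dihydroxypropan-2-yl]-5-methoxybenzyl}dihydrofuran-2(3H)-one | COc1cc(C[C@H]2C(=O)OC[C@@H]2Cc2cc(OC)c(OCc3ccccc3)c([C@H](CO)[C@@H](O)c3ccc(OCc4ccccc4)c(OC)c3)c2)ccc1OCc1ccccc1 | intermediate
21 | (3R,4R)-3-(4-hydroxy-3-methoxybenzyl)-4-{4-hydroxy-3-[(1R,2R)-1-(4-hydroxy-3-methoxyphenyl)-1,3-dihydroxypropan-2-yl]-5-methoxybenzyl}dihydrofuran-2(3H)-one (CNP0109231.2) | COc1cc(C[C@H]2C(=O)OC[C@@H]2Cc2cc(OC)c(O)c([C@H](CO)[C@@H](O)c3ccc(O)c(OC)c3)c2)ccc1O | target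

**Step count and risks**

Total: 12 steps. Longest linear sequence: 11 steps (steps 1–6 and 8–12 from alcohol 1); step 7 is a one-step side branch.

Most likely to fail, in order:

Step 5 (proposed new method). The hindered 1,2-disubstituted alkene may not be activated inside the catalyst pocket. The para-alkoxybenzyl cation may live long enough for the chiral anion to lose control of the alkene face. Formaldehyde may hydroxymethylate the electron-rich ring C instead of adding to the alkene. The fallback uses known auxiliary-controlled anti-aldol chemistry, sets out from 4 and returns at 10; steps 2–6 are then not needed, and step 1 still supplies bromide 2 for step 9. Aldehyde 4 is O-benzylated (BnBr, K2CO3, DMF) to 2-(benzyloxy)-5-bromo-3-methoxybenzaldehyde F1. A Wittig reaction with methoxymethylenetriphenylphosphorane gives the enol ether 1-(benzyloxy)-4-bromo-2-methoxy-6-(2-methoxyethenyl)benzene F2 (E/Z mixture). Hydrolysis (aq. HCl, THF) gives 2-(2-benzyloxy-5-bromo-3-methoxyphenyl)acetaldehyde F3, and Pinnick oxidation gives 2-(2-benzyloxy-5-bromo-3-methoxyphenyl)acetic acid F4. Acylation of lithiated (R)-4-benzyloxazolidin-2-one through the mixed pivalic anhydride gives the N-arylacetyl oxazolidinone F5. The (R)-auxiliary is expected to be the matching one, by analogy with alkylation of chelated Z-enolates anti to the benzyl group; if the facial sense proves opposite, its enantiomer is used. Magnesium chloride-catalysed anti-aldol addition to commercial 4-(benzyloxy)-3-methoxybenzaldehyde (MgCl2, Et3N, TMSCl, EtOAc) gives the silylated aldol adduct F6. Work-up with TFA/MeOH gives the (2S,3R) anti-aldol imide F7. LiBH4 (THF, H2O, 0 °C) removes the auxiliary to give (1R,2R)-2-(2-benzyloxy-5-bromo-3-methoxyphenyl)-1-(4-benzyloxy-3-methoxyphenyl)propane-1,3-diol F8. CH2Br2/NaH in DMF closes the methylene acetal and gives 10.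

Step 8. Magnesium insertion into the electron-rich bromide may be incomplete, the aryl-metal may be protonated, or it may attack the lactone or ester carbonyl instead of opening the cyclopropane. The fallback builds the lactone by Stobbe condensation and asymmetric hydrogenation, sets out from 10 and returns at 18; steps 7, 9 and 10 are then not needed. Bromine–lithium exchange (n-BuLi, THF, −78 °C) and DMF give 4-benzyloxy-3-[(4R,5R)-4-(4-benzyloxy-3-methoxyphenyl)-1,3-dioxan-5-yl]-5-methoxybenzaldehyde F9. Stobbe condensation with dimethyl succinate (NaOMe, MeOH, reflux) gives the (E)-arylidene succinic acid monomethyl ester F10. Hydrogenation with a rhodium–chiral bisphosphine catalyst sets the (R) centre in the benzylsuccinate half-ester F11. Selective reduction of the ester beside the carboxylate (KOH, then Ca(BH4)2, EtOH) and lactonisation on mild acidification give the (R)-4-(arylmethyl)dihydrofuran-2(3H)-one F12. Deprotonation (LiHMDS, THF, −78 °C) and alkylation with bromide 2, anti to the C4 substituent, give 18.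

Step 11. The silyl triflate may attack the lactone (silyl ketene acetal formation and C3 epimerisation), or the hindered acetal may open so slowly that forcing conditions ionise the para-alkoxybenzylic C–O bond, with loss of configuration at C-α. The fallback removes the acetal early and carries the diol as silyl ethers, sets out from 10 and returns at 20. The formal is cleaved on 10 with the same reagent pair, where no lactone is present, to give the diol F8; if ionisation is the failure, the aldol sequence above supplies F8 without a formal ever being formed. TBSOTf/2,6-lutidine gives the bis(tert-butyldimethylsilyl) ether F13. Magnesium insertion (Mg, LiCl, THF) gives the arylmagnesium bromide F14, which opens 14 under copper catalysis to the lactone ester F15. Alkylation with 2 (NaH) gives the quaternary lactone ester F16, and Krapcho dealkoxycarbonylation gives the trans lactone bis-silyl ether F17. TBAF buffered with AcOH in THF removes both silyl ethers without acid and gives 20, which enters step 12.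

**Further compounds**

F1 | step 5 | 2-(benzyloxy)-5-bromo-3-methoxybenzaldehyde | COc1cc(Br)cc(C=O)c1OCc1ccccc1
F2 | step 5 | 1-(benzyloxy)-4-bromo-2-methoxy-6-(2-methoxyethenyl)benzene (E/Z mixture) | COC=Cc1cc(Br)cc(OC)c1OCc1ccccc1
F3 | step 5 | 2-(2-benzyloxy-5-bromo-3-methoxyphenyl)acetaldehyde | O=CCc1cc(Br)cc(OC)c1OCc1ccccc1
F4 | step 5 | 2-(2-benzyloxy-5-bromo-3-methoxyphenyl)acetic acid | OC(=O)Cc1cc(Br)cc(OC)c1OCc1ccccc1
F5 | step 5 | (4R)-4-benzyl-3-[2-(2-benzyloxy-5-bromo-3-methoxyphenyl)acetyl]oxazolidin-2-one | COc1cc(Br)cc(CC(=O)N2[C@H](Cc3ccccc3)COC2=O)c1OCc1ccccc1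
F6 | step 5 | (4R)-4-benzyl-3-[(2S,3R)-2-(2-benzyloxy-5-bromo-3-methoxyphenyl)-3-(4-benzyloxy-3-methoxyphenyl)-3-(trimethylsilyloxy)propanoyl]oxazolidin-2-one | COc1cc(Br)cc([C@H](C(=O)N2[C@H](Cc3ccccc3)COC2=O)[C@@H](O[Si](C)(C)C)c2ccc(OCc3ccccc3)c(OC)c2)c1OCc1ccccc1
F7 | step 5 | (4R)-4-benzyl-3-[(2S,3R)-2-(2-benzyloxy-5-bromo-3-methoxyphenyl)-3-(4-benzyloxy-3-methoxyphenyl)-3-hydroxypropanoyl]oxazolidin-2-one | COc1cc(Br)cc([C@H](C(=O)N2[C@H](Cc3ccccc3)COC2=O)[C@@H](O)c2ccc(OCc3ccccc3)c(OC)c2)c1OCc1ccccc1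
F8 | step 5 | (1R,2R)-2-(2-benzyloxy-5-bromo-3-methoxyphenyl)-1-(4-benzyloxy-3-methoxyphenyl)propane-1,3-diol | COc1cc(Br)cc([C@H](CO)[C@@H](O)c2ccc(OCc3ccccc3)c(OC)c2)c1OCc1ccccc1
F9 | step 8 | 4-benzyloxy-3-[(4R,5R)-4-(4-benzyloxy-3-methoxyphenyl)-1,3-dioxan-5-yl]-5-methoxybenzaldehyde | COc1cc(C=O)cc([C@@H]2COCO[C@H]2c2ccc(OCc3ccccc3)c(OC)c2)c1OCc1ccccc1
F10 | step 8 | (E)-4-{4-benzyloxy-3-[(4R,5R)-4-(4-benzyloxy-3-methoxyphenyl)-1,3-dioxan-5-yl]-5-methoxyphenyl}-3-(methoxycarbonyl)but-3-enoic acid | COC(=O)/C(CC(=O)O)=C/c1cc(OC)c(OCc2ccccc2)c([C@@H]2COCO[C@H]2c2ccc(OCc3ccccc3)c(OC)c2)c1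
F11 | step 8 | (3R)-4-{4-benzyloxy-3-[(4R,5R)-4-(4-benzyloxy-3-methoxyphenyl)-1,3-dioxan-5-yl]-5-methoxyphenyl}-3-(methoxycarbonyl)butanoic acid | COC(=O)[C@@H](CC(=O)O)Cc1cc(OC)c(OCc2ccccc2)c([C@@H]2COCO[C@H]2c2ccc(OCc3ccccc3)c(OC)c2)c1
F12 | step 8 | (4R)-4-{4-benzyloxy-3-[(4R,5R)-4-(4-benzyloxy-3-methoxyphenyl)-1,3-dioxan-5-yl]-5-methoxybenzyl}dihydrofuran-2(3H)-one | O=C1C[C@@H](Cc2cc(OC)c(OCc3ccccc3)c([C@@H]3COCO[C@H]3c3ccc(OCc4ccccc4)c(OC)c3)c2)CO1
F13 | step 11 | (1R,2R)-2-(2-benzyloxy-5-bromo-3-methoxyphenyl)-1-(4-benzyloxy-3-methoxyphenyl)-1,3-bis(tert-butyldimethylsilyloxy)propane | COc1cc(Br)cc([C@H](CO[Si](C)(C)C(C)(C)C)[C@@H](O[Si](C)(C)C(C)(C)C)c2ccc(OCc3ccccc3)c(OC)c2)c1OCc1ccccc1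
F14 | step 11 | arylmagnesium bromide from F13 | COc1cc([Mg]Br)cc([C@H](CO[Si](C)(C)C(C)(C)C)[C@@H](O[Si](C)(C)C(C)(C)C)c2ccc(OCc3ccccc3)c(OC)c2)c1OCc1ccccc1
F15 | step 11 | methyl (3S,4R)-4-{4-benzyloxy-3-[(1R,2R)-1-(4-benzyloxy-3-methoxyphenyl)-1,3-bis(tert-butyldimethylsilyloxy)propan-2-yl]-5-methoxybenzyl}-2-oxotetrahydrofuran-3-carboxylate | COC(=O)[C@H]1C(=O)OC[C@@H]1Cc1cc(OC)c(OCc2ccccc2)c([C@H](CO[Si](C)(C)C(C)(C)C)[C@@H](O[Si](C)(C)C(C)(C)C)c2ccc(OCc3ccccc3)c(OC)c2)c1
F16 | step 11 | methyl (3R,4R)-3-(4-benzyloxy-3-methoxybenzyl)-4-{4-benzyloxy-3-[(1R,2R)-1-(4-benzyloxy-3-methoxyphenyl)-1,3-bis(tert-butyldimethylsilyloxy)propan-2-yl]-5-methoxybenzyl}-2-oxotetrahydrofuran-3-carboxylate | COc1cc(C[C@@]2(C(=O)OC)C(=O)OC[C@@H]2Cc2cc(OC)c(OCc3ccccc3)c([C@H](CO[Si](C)(C)C(C)(C)C)[C@@H](O[Si](C)(C)C(C)(C)C)c3ccc(OCc4ccccc4)c(OC)c3)c2)ccc1OCc1ccccc1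
F17 | step 11 | (3R,4R)-3-(4-benzyloxy-3-methoxybenzyl)-4-{4-benzyloxy-3-[(1R,2R)-1-(4-benzyloxy-3-methoxyphenyl)-1,3-bis(tert-butyldimethylsilyloxy)propan-2-yl]-5-methoxybenzyl}dihydrofuran-2(3H)-one | COc1cc(C[C@H]2C(=O)OC[C@@H]2Cc2cc(OC)c(OCc3ccccc3)c([C@H](CO[Si](C)(C)C(C)(C)C)[C@@H](O[Si](C)(C)C(C)(C)C)c3ccc(OCc4ccccc4)c(OC)c3)c2)ccc1OCc1ccccc1
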